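**Retrosynthetic overview**

- The strategy rests on the quaternary benzylic carbon C8, which carries the oxirane oxygen and two oxygenated methylenes (oxirane carbon C9 and acyloxymethyl carbon C10). The unit C9–C8(O)–C10 is therefore the opened form of a 3-aryl oxetane oxygenated at C3, in which C9 and C10 are mirror-related ring methylenes.
- Last disconnections: the oxirane C8–O–C9 from a bromohydrin (O8 onto C9–Br), and the two (R)-2-methylbutanoates at C7 and C10 from one double esterification of a bromo triol.
- Key disconnection: the C9–Br bond, made by catalyst-controlled bromide opening of a prochiral 3-aryl-3-silyloxyoxetane that already bears the aryl angelate. This sets C8, and the former oxetane oxygen ends as the C10 ester oxygen.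
- The oxetane is assembled from an aryllithium (from a protected 4-bromo-3-hydroxybenzyl alcohol) and a bought oxetanone. The angelate goes onto the phenol before the opening.
- Ring order: benzene ring bought; oxetane brought in intact and cleaved in the key step; oxirane closed in the final step.

Key step: step 8

Remark: squaramide A denotes 3-{[3,5-bis(trifluoromethyl)phenyl]amino}-4-({(2S)-3,3-dimethyl-1-oxo-1-[(2R)-2-(phenanthren-9-yl)pyrrolidin-1-yl]butan-2-yl}amino)cyclobut-3-ene-1,2-dione or its mirror image; the antipode that leads to (S)-14 is to be assigned by a trial opening, and (2R)-2-methylbutanoic acid is taken to be purchasable in high enantiomeric purity.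

**Step 1**
Reactants: 1 methyl 4-bromo-3-hydroxybenzoate
Product: 2 methyl 3-(benzyloxy)-4-bromobenzoate
Conditions: BnBr, K2CO3, DMF, rt
Reagents that add atoms: benzyl bromide, BrCc1ccccc1
Why: Williamson etherification of the phenoxide with benzyl bromide should be clean, the methyl ester being inert to K2CO3 in DMF at room temperature.

**Step 2**
Reactants: 2 methyl 3-(benzyloxy)-4-bromobenzoate
Product: 3 [3-(benzyloxy)-4-bromophenyl]methanol
Conditions: i-Bu2AlH, CH2Cl2, −78 → 0 °C; aq. potassium sodium tartrate
Reagents that add atoms: none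
Why: Hydride reduction of the ester with i-Bu2AlH should give the primary benzylic alcohol (future C7–OH) without touching the aryl bromide or the benzyl ether.

**Step 3**
Reactants: 3 [3-(benzyloxy)-4-bromophenyl]methanol
Product: 4 {[3-(benzyloxy)-4-bromophenyl]methoxy}(tert-butyl)dimethylsilane
Conditions: TBSCl, imidazole, CH2Cl2, rt
Reagents that add atoms: tert-butyldimethylsilyl chloride, CC(C)(C)[Si](C)(C)Cl
Why: Imidazole-promoted silylation of the primary alcohol gives a TBS ether that should withstand n-BuLi, hydrogenolysis in EtOAc and the acylation to come.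

**Step 4**
Reactants: 4 {[3-(benzyloxy)-4-bromophenyl]methoxy}(tert-butyl)dimethylsilane; 5 oxetan-3-one
Product: 7 3-[2-(benzyloxy)-4-({[tert-butyl(dimethyl)silyl]oxy}methyl)phenyl]oxetan-3-ol, via aryllithium 6 (not isolated)
Conditions: n-BuLi, THF, −78 °C; then 5, −78 → −40 °C; aq. NH4Cl
Reagents that add atoms: n-butyllithium, [Li]CCCC (its lithium stands only in intermediate 6; no atom of it remains in 7)
Why: Bromine–lithium exchange at −78 °C is faster than deprotonation of the benzyl ether, and 1,2-addition of the aryllithium to the strained ketone brings in C8, C9, C10 and both their oxygens in one C–C bond formation; the carbinol carbon is not yet stereogenic because the two ring methylenes are identical.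

**Step 5**
Reactants: 7 3-[2-(benzyloxy)-4-({[tert-butyl(dimethyl)silyl]oxy}methyl)phenyl]oxetan-3-ol
Product: 8 3-[4-({[tert-butyl(dimethyl)silyl]oxy}methyl)-2-hydroxyphenyl]oxetan-3-ol
Conditions: H2 (1 atm), Pd/C, EtOAc, rt
Reagents that add atoms: none
Why: Hydrogenolysis of the aryl benzyl ether over Pd/C in neutral EtOAc should be much faster than cleavage of the benzylic silyl ether or of the tertiary benzylic C–O bond, and acid is excluded because it would let the freed phenol attack the oxetane.

**Step 6**
Reactants: 8 3-[4-({[tert-butyl(dimethyl)silyl]oxy}methyl)-2-hydroxyphenyl]oxetan-3-ol; 9 angelic acid [(2Z)-2-methylbut-2-enoic acid]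
Product: 11 5-({[tert-butyl(dimethyl)silyl]oxy}methyl)-2-(3-hydroxyoxetan-3-yl)phenyl (2Z)-2-methylbut-2-enoate, via mixed anhydride 10 (not isolated)
Conditions: 9, 2,4,6-Cl3C6H2COCl, Et3N, toluene, rt; then 8, 0 °C → rt
Reagents that add atoms: 2,4,6-trichlorobenzoyl chloride, O=C(Cl)c1c(Cl)cc(Cl)cc1Cl (its aroyl group is held only in intermediate 10; 11 keeps no atom of it)
Why: Yamaguchi-type acylation, in which the phenoxide attacks the unhindered angeloyl carbonyl of the mixed anhydride while the hindered tertiary hydroxyl stays free; this activation mode is the one relied on to keep the Z geometry of angelic acid, and it removes the free phenol before any electrophilic activation of the oxetane.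

**Step 7**
Reactants: 11 5-({[tert-butyl(dimethyl)silyl]oxy}methyl)-2-(3-hydroxyoxetan-3-yl)phenyl (2Z)-2-methylbut-2-enoate
Product: 12 5-({[tert-butyl(dimethyl)silyl]oxy}methyl)-2-{3-[(trimethylsilyl)oxy]oxetan-3-yl}phenyl (2Z)-2-methylbut-2-enoate
Conditions: TMSCl, imidazole, DMF, 0 °C
Reagents that add atoms: chlorotrimethylsilane, C[Si](C)(C)Cl
Why: Silylation of the tertiary hydroxyl removes the only protic group, which would otherwise consume TMSBr and release HBr (a source of uncatalysed, racemic opening), and it turns the substrate into a plain 3,3-disubstituted oxetane; the carbon remains non-stereogenic.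

**Step 8**
Reactants: 12 5-({[tert-butyl(dimethyl)silyl]oxy}methyl)-2-{3-[(trimethylsilyl)oxy]oxetan-3-yl}phenyl (2Z)-2-methylbut-2-enoate
Product: 14 2-[(2S)-1-bromo-2,3-dihydroxypropan-2-yl]-5-({[tert-butyl(dimethyl)silyl]oxy}methyl)phenyl (2Z)-2-methylbut-2-enoate, via bis-TMS ether 13 (not isolated)
Conditions: TMSBr, squaramide A (10 mol %), t-BuOMe, −78 °C; then citric acid, MeOH, 0 °C
Reagents that add atoms: bromotrimethylsilane, C[Si](C)(C)Br
Why: The squaramide binds the bromide of TMSBr and so passes the silyl group to the oxetane oxygen; the chiral squaramide·bromide/silyloxetanium ion pair then collapses by SN2 attack of bromide on one of the two mirror-related ring methylenes (C9), which forms C9–Br, breaks C9–O and releases the ring strain. No ring is closed here; the four-membered ring is opened. The closest known reaction type is the chiral-squaramide-catalysed enantioselective addition of TMSBr to 3,3-disubstituted oxetanes. The new stereocentre C8 is set by the catalyst (antipode chosen to give S), and citric acid in methanol then strips both TMS ethers without touching C8. The step needs discrimination of the two methylenes, which the large difference between the twisted ortho-acyloxyaryl group and the small OSiMe3 group on C8 should provide, and bimolecular opening instead of ionisation at C8, which the electron-poor acyloxyarene, the absence of any HBr source and the low temperature should provide.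

**Step 9**
Reactants: 14 2-[(2S)-1-bromo-2,3-dihydroxypropan-2-yl]-5-({[tert-butyl(dimethyl)silyl]oxy}methyl)phenyl (2Z)-2-methylbut-2-enoate
Product: 15 2-[(2S)-1-bromo-2,3-dihydroxypropan-2-yl]-5-(hydroxymethyl)phenyl (2Z)-2-methylbut-2-enoate
Conditions: HF·pyridine, pyridine, THF, 0 °C → rt
Reagents that add atoms: none
Why: Fluoride cleavage of the primary TBS ether under buffered, weakly acidic conditions generates no alkoxide, so the bromohydrin should not close early and the aryl ester should not migrate.

**Step 10**
Reactants: 15 2-[(2S)-1-bromo-2,3-dihydroxypropan-2-yl]-5-(hydroxymethyl)phenyl (2Z)-2-methylbut-2-enoate; 16 (2R)-2-methylbutanoic acid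
Product: 17 (2S)-3-bromo-2-hydroxy-2-[2-{[(2Z)-2-methylbut-2-enoyl]oxy}-4-({[(2R)-2-methylbutanoyl]oxy}methyl)phenyl]propyl (2R)-2-methylbutanoate
Conditions: 16 (2.4 equiv), DCC, 4-(dimethylamino)pyridine (DMAP, cat.), CH2Cl2, 0 °C → rt
Reagents that add atoms: none
Why: Steglich esterification acylates the C7 and C10 primary hydroxyls in one operation while the tertiary hydroxyl is too hindered; no acid chloride and hence no ketene is involved, so the acyl α-stereocentres are kept, and acylating C10 before the oxirane exists excludes a Payne rearrangement of a free glycidol.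

**Step 11**
Reactants: 17 (2S)-3-bromo-2-hydroxy-2-[2-{[(2Z)-2-methylbut-2-enoyl]oxy}-4-({[(2R)-2-methylbutanoyl]oxy}methyl)phenyl]propyl (2R)-2-methylbutanoate
Product: 18 target, 2-[(2R)-2-({[(2R)-2-methylbutanoyl]oxy}methyl)oxiran-2-yl]-5-({[(2R)-2-methylbutanoyl]oxy}methyl)phenyl (2Z)-2-methylbut-2-enoate
Conditions: Ag2O, 4 Å MS, CH2Cl2, rt, dark
Reagents that add atoms: none
Why: Halohydrin ring closure (intramolecular Williamson, 3-exo-tet) assisted by the halophilic Ag2O needs no free alkoxide and should therefore outrun acyl migration from the neighbouring esters; only the O–H and C9–Br bonds react, so C8 keeps its spatial arrangement and its descriptor changes from S to R only because the CIP priorities of C9 and C10 are exchanged.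

**Compound list**

1 | methyl 4-bromo-3-hydroxybenzoate | COC(=O)c1ccc(Br)c(O)c1 | starting material
2 | methyl 3-(benzyloxy)-4-bromobenzoate | COC(=O)c1ccc(Br)c(OCc2ccccc2)c1 | intermediate
3 | [3-(benzyloxy)-4-bromophenyl]methanol | OCc1ccc(Br)c(OCc2ccccc2)c1 | intermediate
4 | {[3-(benzyloxy)-4-bromophenyl]methoxy}(tert-butyl)dimethylsilane | CC(C)(C)[Si](C)(C)OCc1ccc(Br)c(OCc2ccccc2)c1 | intermediate
5 | oxetan-3-one | O=C1COC1 | starting material
6 | [2-(benzyloxy)-4-({[tert-butyl(dimethyl)silyl]oxy}methyl)phenyl]lithium | [Li]c1ccc(CO[Si](C)(C)C(C)(C)C)cc1OCc1ccccc1 | intermediate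
7 | 3-[2-(benzyloxy)-4-({[tert-butyl(dimethyl)silyl]oxy}methyl)phenyl]oxetan-3-ol | CC(C)(C)[Si](C)(C)OCc1ccc(C2(O)COC2)c(OCc2ccccc2)c1 | intermediate
8 | 3-[4-({[tert-butyl(dimethyl)silyl]oxy}methyl)-2-hydroxyphenyl]oxetan-3-ol | CC(C)(C)[Si](C)(C)OCc1ccc(C2(O)COC2)c(O)c1 | intermediate
9 | angelic acid, (2Z)-2-methylbut-2-enoic acid | C/C=C(/C)C(=O)O | starting material
10 | (2Z)-2-methylbut-2-enoic 2,4,6-trichlorobenzoic anhydride | C/C=C(/C)C(=O)OC(=O)c1c(Cl)cc(Cl)cc1Cl | intermediate
11 | 5-({[tert-butyl(dimethyl)silyl]oxy}methyl)-2-(3-hydroxyoxetan-3-yl)phenyl (2Z)-2-methylbut-2-enoate | C/C=C(/C)C(=O)Oc1cc(CO[Si](C)(C)C(C)(C)C)ccc1C1(O)COC1 | intermediate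
12 | 5-({[tert-butyl(dimethyl)silyl]oxy}methyl)-2-{3-[(trimethylsilyl)oxy]oxetan-3-yl}phenyl (2Z)-2-methylbut-2-enoate | C/C=C(/C)C(=O)Oc1cc(CO[Si](C)(C)C(C)(C)C)ccc1C1(O[Si](C)(C)C)COC1 | intermediate
13 | 2-{(2S)-1-bromo-2,3-bis[(trimethylsilyl)oxy]propan-2-yl}-5-({[tert-butyl(dimethyl)silyl]oxy}methyl)phenyl (2Z)-2-methylbut-2-enoate | C/C=C(/C)C(=O)Oc1cc(CO[Si](C)(C)C(C)(C)C)ccc1[C@](O[Si](C)(C)C)(CO[Si](C)(C)C)CBr | intermediate
14 | 2-[(2S)-1-bromo-2,3-dihydroxypropan-2-yl]-5-({[tert-butyl(dimethyl)silyl]oxy}methyl)phenyl (2Z)-2-methylbut-2-enoate | C/C=C(/C)C(=O)Oc1cc(CO[Si](C)(C)C(C)(C)C)ccc1[C@](O)(CO)CBr | intermediate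
15 | 2-[(2S)-1-bromo-2,3-dihydroxypropan-2-yl]-5-(hydroxymethyl)phenyl (2Z)-2-methylbut-2-enoate | C/C=C(/C)C(=O)Oc1cc(CO)ccc1[C@](O)(CO)CBr | intermediate
16 | (2R)-2-methylbutanoic acid | CC[C@@H](C)C(=O)O | starting material
17 | (2S)-3-bromo-2-hydroxy-2-[2-{[(2Z)-2-methylbut-2-enoyl]oxy}-4-({[(2R)-2-methylbutanoyl]oxy}methyl)phenyl]propyl (2R)-2-methylbutanoate | C/C=C(/C)C(=O)Oc1cc(COC(=O)[C@H](C)CC)ccc1[C@](O)(COC(=O)[C@H](C)CC)CBr | intermediate
18 | 2-[(2R)-2-({[(2R)-2-methylbutanoyl]oxy}methyl)oxiran-2-yl]-5-({[(2R)-2-methylbutanoyl]oxy}methyl)phenyl (2Z)-2-methylbut-2-enoate (CNP0166772.1) | C/C=C(/C)C(=O)Oc1cc(COC(=O)[C@H](C)CC)ccc1[C@]1(COC(=O)[C@H](C)CC)CO1 | target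

**Totals**

Total step count: 11.
Longest linear sequence: 11 steps (1 to 18); 5, 9 and 16 are bought and enter directly.

**Steps most likely to fail**

1. Step 8. The catalyst may not tell the two ring methylenes apart well enough, so that the enantiomeric excess is low, or uncatalysed opening may compete. The fallback sets out from 14 of whatever enantiomeric purity and returns at 18; it makes the oxirane by oxygen transfer to an alkene instead.
 - Zinc dust in EtOH/AcOH should remove bromide and the tertiary hydroxyl by reductive β-elimination and give the achiral 2-arylallyl alcohol F1.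
 - Sharpless asymmetric epoxidation (Ti(OiPr)4, L-(+)-diisopropyl tartrate, t-BuOOH, 4 Å MS, CH2Cl2, −20 °C) should then build the oxirane C8–O–C9 under reagent control and give the (S)-epoxy alcohol F2. The tartrate antipode follows from the usual facial rule for allylic alcohols.
 - The C10 hydroxyl is esterified at once with 16 (DCC, cat. DMAP) to the silyl-protected epoxy monoester F3, which shuts off Payne rearrangement.
 - TBAF buffered with AcOH frees the C7 alcohol F4, and a second carbodiimide esterification with 16 leads to 18.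

2. Step 11. Transfer of the C10 acyl group or of the aryl angeloyl group to the tertiary oxygen, or a silver-assisted 1,2-aryl shift, may compete with ring closure. The fallback sets out from 15 and returns at 18 by reversing the order of the last two operations. Ag2O in THF should close the oxirane on the triol, where no ester sits next to the reacting hydroxyl, and give the epoxy diol F5. Both primary hydroxyls of F5 are then esterified with 16 (DCC, cat. DMAP, 0 °C, no strong base, so that Payne rearrangement is avoided) to give 18.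

3. Step 6. The activated angeloyl unit may isomerise from Z to E (tiglate formation), or acyl transfer may be slow enough for the phenoxide to attack the oxetane. The fallback sets out from 8 and returns at 11 by palladium-catalysed aryloxycarbonylation. Phenol 8 is coupled with (Z)-2-bromobut-2-ene and CO (1 atm) using Pd(OAc)2/Xantphos and Et3N in toluene at about 60 °C. The acyl group is assembled on palladium from the vinyl bromide with retention of alkene geometry, so no activated angelic acid derivative is present at any time. No new compound arises on this path (F0).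

**Further compounds**

F1 | step 8 | 5-({[tert-butyl(dimethyl)silyl]oxy}methyl)-2-(3-hydroxyprop-1-en-2-yl)phenyl (2Z)-2-methylbut-2-enoate | C/C=C(/C)C(=O)Oc1cc(CO[Si](C)(C)C(C)(C)C)ccc1C(=C)CO
F2 | step 8 | 5-({[tert-butyl(dimethyl)silyl]oxy}methyl)-2-[(2S)-2-(hydroxymethyl)oxiran-2-yl]phenyl (2Z)-2-methylbut-2-enoate | C/C=C(/C)C(=O)Oc1cc(CO[Si](C)(C)C(C)(C)C)ccc1[C@]1(CO)CO1
F3 | step 8 | {(2R)-2-[4-({[tert-butyl(dimethyl)silyl]oxy}methyl)-2-{[(2Z)-2-methylbut-2-enoyl]oxy}phenyl]oxiran-2-yl}methyl (2R)-2-methylbutanoate | C/C=C(/C)C(=O)Oc1cc(CO[Si](C)(C)C(C)(C)C)ccc1[C@]1(COC(=O)[C@H](C)CC)CO1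
F4 | step 8 | {(2R)-2-[4-(hydroxymethyl)-2-{[(2Z)-2-methylbut-2-enoyl]oxy}phenyl]oxiran-2-yl}methyl (2R)-2-methylbutanoate | C/C=C(/C)C(=O)Oc1cc(CO)ccc1[C@]1(COC(=O)[C@H](C)CC)CO1
F5 | step 11 | 5-(hydroxymethyl)-2-[(2S)-2-(hydroxymethyl)oxiran-2-yl]phenyl (2Z)-2-methylbut-2-enoate | C/C=C(/C)C(=O)Oc1cc(CO)ccc1[C@]1(CO)CO1
F0 | step 6 | none | none
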